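**Strategy.** Ring A is assembled from two acyclic pieces by an enantioselective Diels–Alder reaction that joins C2 to C3 and C4 to C5 (drimane-type numbering) in one operation. The diene (C2, C1, C10, C5) is the end of a geraniol-derived triene. The dienophile (C3=C4) is a Z-β-silyl-α-(acetoxymethyl)acrolein made by silylformylation of propargyl acetate. The step exploits the 1,3-dioxygenated C3–C4(CH3)–CH2O array of ring A with its quaternary C4: silicon is the masked 3-hydroxyl, the endo formyl group becomes the axial C4 methyl, and the exo acetoxymethyl arm becomes the angelate-bearing carbon. A proton-initiated cation–olefin cyclization then closes ring B, the C11 carbonate capturing the C8 cation.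

Key step: step 5

**Remarks before the steps**

- Numbering: ring A = C1–C5, C10; ring B = C5–C10; C11 = CH2O on C9; C12 = CH3 on C8; C13 = CH2O on C4; C14 = CH3 on C4; C15 = CH3 on C10. α/β are used in the relative sense only: β is the face of C15. The target is (3R,4S,5S,8S,9R,10R) with 3β-OH, 4α-CH2O-angelate, 4β-CH3, 5α-H, 8α-OH, 8β-CH3, 9β-CH2OAr and 10β-CH3.
- Assumption: the (R)-oxazaborolidinium ion of step 5 is assumed to direct the diene to the enal face that leads to 8; if the opposite sense is found, its (S)-antipode is used in the same way.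

**Route**

Step 1
Reactants: 1 geraniol
Product: 2 geranyl methyl carbonate
Conditions: ClCO2Me, pyridine, CH2Cl2, 0 °C to rt
Reagents that add atoms: methyl chloroformate COC(=O)Cl
Why: O-acylation of the primary allylic alcohol by a chloroformate gives the carbonate, which deactivates the neighbouring alkene toward oxidation and protonation and is the internal nucleophile of step 7; no stereocentre is formed.

Step 2
Reactants: 2 geranyl methyl carbonate
Product: 4 (2E,6E)-3,7-dimethyl-8-oxoocta-2,6-dien-1-yl methyl carbonate, via allylic alcohol 3 (not isolated)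
Conditions: SeO2 (0.1 equiv), t-BuOOH (2 equiv), salicylic acid (0.1 equiv), CH2Cl2, rt; then MnO2 (10 equiv), CH2Cl2, rt
Reagents that add atoms: selenium dioxide O=[Se]=O; tert-butyl hydroperoxide CC(C)(C)OO
Why: Riley allylic oxidation (ene reaction then [2,3]-sigmatropic shift) attacks the E-methyl group of the more electron-rich terminal alkene, and MnO2 converges alcohol and aldehyde on the E-enal with the alkene geometry kept.

Step 3
Reactants: 4 (2E,6E)-3,7-dimethyl-8-oxoocta-2,6-dien-1-yl methyl carbonate
Product: 5 (2E,6E)-3,7-dimethylnona-2,6,8-trien-1-yl methyl carbonate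
Conditions: Ph3PCH3Br, KN(SiMe3)2, THF, −78 to 0 °C
Reagents that add atoms: methyltriphenylphosphonium bromide C[P+](c1ccccc1)(c1ccccc1)c1ccccc1.[Br-]
Why: Wittig methylenation of the enal gives the E-configured 1,3-diene C2=C1–C10=C5, the aldehyde reacting far faster than the carbonate; the trisubstituted alkene geometry is untouched.

Step 4
Reactants: 6 propargyl acetate
Product: 7 (2Z)-3-[dimethyl(phenyl)silyl]-2-formylprop-2-en-1-yl acetate
Conditions: PhMe2SiH, CO (20 atm), Rh4(CO)12 (0.5 mol %), Et3N (cat.), toluene, 90 °C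
Reagents that add atoms: dimethylphenylsilane C[SiH](C)c1ccccc1; carbon monoxide [C-]#[O+]
Why: Rhodium-catalysed silylformylation of a terminal alkyne adds silyl and formyl groups syn with silicon at the terminal carbon, which fixes the Z geometry (Si cis to CHO) that the cycloaddition turns into the cis C3/C14 relationship.

Step 5
Reactants: 5 (2E,6E)-3,7-dimethylnona-2,6,8-trien-1-yl methyl carbonate; 7 (2Z)-3-[dimethyl(phenyl)silyl]-2-formylprop-2-en-1-yl acetate
Product: 8 [(1S,2S,6R)-6-[dimethyl(phenyl)silyl]-1-formyl-2-[(3E)-5-(methoxycarbonyloxy)-3-methylpent-3-en-1-yl]-3-methylcyclohex-3-en-1-yl]methyl acetate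
Conditions: 5 (1.5 equiv), (R)-1-(2-methylphenyl)-3,3-diphenyltetrahydro-1H,3H-pyrrolo[1,2-c][1,3,2]oxazaborole·HN(SO2CF3)2 (20 mol %), CH2Cl2, −78 to −40 °C
Reagents that add atoms: none
Why: Normal-electron-demand [4+2] cycloaddition in which the Lewis acid-bound enal 7 adds across C2 and C5 of diene 5 in a concerted, asynchronous transition state; the closest known reaction type is the oxazaborolidinium-catalysed Diels–Alder reaction of α-substituted enals with acyclic dienes. Ring A is closed as a cyclohexene by the suprafacial intermolecular [4+2] union of the two components, C2–C3 and C4–C5 being formed together. C3 and C4 are set relative to each other by the Z geometry of 7 (silicon cis to formyl), C5 relative to C4 by the E geometry of the diene and the endo orientation of the bound formyl group (formyl cis to C6, the larger acetoxymethyl arm exo), and the absolute configuration by the catalyst, which shields one face of the bound enal. The step needs ortho regiochemistry, endo selectivity and site selectivity: the formyl-bearing carbon (smaller LUMO coefficient) bonds to the substituted diene terminus C5 while the bulky silyl-bearing carbon bonds to the unhindered CH2 terminus, and the isolated, carbonate-deactivated C8=C9 alkene cannot act as a diene.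

Step 6
Reactants: 8 cycloadduct aldehyde
Product: 10 [(1S,2S,6R)-6-[dimethyl(phenyl)silyl]-2-[(3E)-5-(methoxycarbonyloxy)-3-methylpent-3-en-1-yl]-1,3-dimethylcyclohex-3-en-1-yl]methyl acetate, via tosylhydrazone 9 (not isolated)
Conditions: TsNHNH2, EtOH, rt; then catecholborane, CHCl3, 0 °C; NaOAc·3H2O, 60 °C
Reagents that add atoms: none
Why: Hydrazone formation and hydride reduction with loss of sulfinate and N2 (Kabalka variant of the Caglioti deoxygenation) should turn the neopentyl formyl group into the C14 methyl group under near-neutral conditions that spare acetate, carbonate, silane and both alkenes; no stereocentre is touched.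

Step 7
Reactants: 10 monocyclic silane
Product: 12 13-acetoxy-3β-[dimethyl(phenyl)silyl] decalin 8α,11-cyclic carbonate (3R,4S,5S,8S,9R,10R), via dioxanylium ion 11 (not isolated)
Conditions: FSO3H (5 equiv), 2-nitropropane, −78 °C; then Et3N, −78 °C to rt; aq. NaHCO3
Reagents that add atoms: none
Why: Proton-initiated cation–olefin cyclization: Markovnikov protonation of the more basic ring alkene gives the tertiary C10 cation, which is attacked by C9 of the E-alkene through a chair transition state from the face opposite the axial C14 methyl group (6-endo closure of ring B; trans-decalin with C15 β and C11 equatorial), the carbonate carbonyl then captures the C8 cation anti to the new bond (8α-oxygen, 8β-methyl) as the acetate group does in the fluorosulfonic acid cyclization of farnesyl acetate, and triethylamine removes the O-methyl group of the resulting dioxanylium ion.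

Step 8
Reactants: 12 silyl cyclic carbonate
Product: 13 13-acetoxy-3β-hydroxy decalin 8α,11-cyclic carbonate (3R,4S,5S,8S,9R,10R)
Conditions: KBr, AcOOH, NaOAc, AcOH, 0 °C to rt
Reagents that add atoms: peracetic acid CC(=O)OO
Why: Fleming–Tamao oxidation (ipso-bromodesilylation of the phenyl group, then peracid-induced 1,2-shift from silicon to oxygen) replaces silicon by hydroxyl with retention and should give the equatorial 3β-alcohol; a silanol formed by loss of the phenyl group in step 7 would be oxidised in the same way.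

Step 9
Reactants: 13 hydroxy cyclic carbonate; 14 umbelliferone (7-hydroxycoumarin)
Product: 16 11-(2-oxo-2H-chromen-7-yloxy) decalin 3β,8α,13-triol (3R,4S,5S,8S,9R,10R), via acetate 15 (not isolated)
Conditions: 14 (1.5 equiv), Cs2CO3 (0.2 equiv), DMF, 130 °C; then K2CO3 (cat.), MeOH, rt; dilute HCl work-up
Reagents that add atoms: none
Why: Decarboxylative O-alkylation of a phenol by a cyclic carbonate: the phenoxide can attack only the primary C11 in an SN2 sense (C8 is tertiary), loss of CO2 makes the opening irreversible and frees the 8α-hydroxyl, and mild methanolysis then removes the acetate; no stereocentre is involved.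

Step 10
Reactants: 16 triol aryl ether; 17 angelic acid [(2Z)-2-methylbut-2-enoic acid]
Product: 19 target 13-angelate (3R,4S,5S,8S,9R,10R), via mixed anhydride 18 (not isolated)
Conditions: 17 (1.2 equiv), 2,4,6-trichlorobenzoyl chloride, Et3N, toluene, rt; then 16, toluene, 75 °C (no DMAP)
Reagents that add atoms: none
Why: Yamaguchi-type acylation through the mixed anhydride should select the primary C13 hydroxyl over the hindered secondary C3 hydroxyl (next to quaternary C4) and the tertiary C8 hydroxyl, and leaving out a nucleophilic catalyst keeps the Z geometry of the angelate.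

**Compound list**

1 | geraniol, (2E)-3,7-dimethylocta-2,6-dien-1-ol | CC(C)=CCC/C(C)=C/CO | starting material
2 | geranyl methyl carbonate | CC(C)=CCC/C(C)=C/COC(=O)OC | intermediate
3 | (2E,6E)-8-hydroxy-3,7-dimethylocta-2,6-dien-1-yl methyl carbonate | OC/C(C)=C/CC/C(C)=C/COC(=O)OC | intermediate (not isolated)
4 | (2E,6E)-3,7-dimethyl-8-oxoocta-2,6-dien-1-yl methyl carbonate | O=C/C(C)=C/CC/C(C)=C/COC(=O)OC | intermediate
5 | (2E,6E)-3,7-dimethylnona-2,6,8-trien-1-yl methyl carbonate | C=C/C(C)=C/CC/C(C)=C/COC(=O)OC | intermediate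
6 | propargyl acetate, prop-2-yn-1-yl acetate | CC(=O)OCC#C | starting material
7 | (2Z)-3-[dimethyl(phenyl)silyl]-2-formylprop-2-en-1-yl acetate (Si cis to CHO) | O=C/C(COC(C)=O)=C\[Si](C)(C)c1ccccc1 | intermediate
8 | [(1S,2S,6R)-6-[dimethyl(phenyl)silyl]-1-formyl-2-[(3E)-5-(methoxycarbonyloxy)-3-methylpent-3-en-1-yl]-3-methylcyclohex-3-en-1-yl]methyl acetate (C3-Si β, C4-CHO β, C4-CH2OAc α, C5-H α) | CC(=O)OC[C@]1(C=O)[C@@H](CC/C(C)=C/COC(=O)OC)C(C)=CC[C@H]1[Si](C)(C)c1ccccc1 | intermediate
9 | 4-methylbenzenesulfonylhydrazone of 8 (E at C=N, ring configuration as in 8) | CC(=O)OC[C@]1(/C=N/NS(=O)(=O)c2ccc(C)cc2)[C@@H](CC/C(C)=C/COC(=O)OC)C(C)=CC[C@H]1[Si](C)(C)c1ccccc1 | intermediate (not isolated)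
10 | [(1S,2S,6R)-6-[dimethyl(phenyl)silyl]-2-[(3E)-5-(methoxycarbonyloxy)-3-methylpent-3-en-1-yl]-1,3-dimethylcyclohex-3-en-1-yl]methyl acetate | CC(=O)OC[C@]1(C)[C@@H](CC/C(C)=C/COC(=O)OC)C(C)=CC[C@H]1[Si](C)(C)c1ccccc1 | intermediate
11 | 2-methoxy-1,3-dioxan-2-ylium fluorosulfate fused at C8–C9 of the trans-decalin (3R,4S,5S,8S,9R,10R) | CC(=O)OC[C@]1(C)[C@H]2CC[C@]3(C)OC(OC)=[O+]C[C@H]3[C@]2(C)CC[C@H]1[Si](C)(C)c1ccccc1.[O-]S(=O)(=O)F | intermediate (not isolated)
12 | 13-acetoxy-3β-[dimethyl(phenyl)silyl]-4β,8β,10β-trimethyl trans-decalin 8α,11-cyclic carbonate (3R,4S,5S,8S,9R,10R) | CC(=O)OC[C@]1(C)[C@H]2CC[C@]3(C)OC(=O)OC[C@H]3[C@]2(C)CC[C@H]1[Si](C)(C)c1ccccc1 | intermediate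
13 | 13-acetoxy-3β-hydroxy trans-decalin 8α,11-cyclic carbonate (3R,4S,5S,8S,9R,10R) | CC(=O)OC[C@]1(C)[C@H]2CC[C@]3(C)OC(=O)OC[C@H]3[C@]2(C)CC[C@H]1O | intermediate
14 | umbelliferone, 7-hydroxy-2H-chromen-2-one | Oc1ccc2ccc(=O)oc2c1 | starting material
15 | 13-acetoxy-11-(2-oxo-2H-chromen-7-yloxy) trans-decalin 3β,8α-diol (3R,4S,5S,8S,9R,10R) | CC(=O)OC[C@]1(C)[C@H]2CC[C@](C)(O)[C@@H](COc3ccc4ccc(=O)oc4c3)[C@]2(C)CC[C@H]1O | intermediate (not isolated)
16 | 11-(2-oxo-2H-chromen-7-yloxy) trans-decalin 3β,8α,13-triol (3R,4S,5S,8S,9R,10R) | OC[C@]1(C)[C@H]2CC[C@](C)(O)[C@@H](COc3ccc4ccc(=O)oc4c3)[C@]2(C)CC[C@H]1O | intermediate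
17 | angelic acid, (2Z)-2-methylbut-2-enoic acid | C/C=C(/C)C(=O)O | starting material
18 | (2Z)-2-methylbut-2-enoic 2,4,6-trichlorobenzoic anhydride | C/C=C(/C)C(=O)OC(=O)c1c(Cl)cc(Cl)cc1Cl | intermediate (not isolated)
19 | CNP0139045.1: 3β,8α-dihydroxy-11-(2-oxo-2H-chromen-7-yloxy) trans-decalin-13-yl (2Z)-2-methylbut-2-enoate (3R,4S,5S,8S,9R,10R) | C/C=C(/C)C(=O)OC[C@]1(C)[C@H]2CC[C@](C)(O)[C@@H](COc3ccc4ccc(=O)oc4c3)[C@]2(C)CC[C@H]1O | target

**Step count and risks**

Total steps: 10. Longest linear sequence: 9 steps (steps 1, 2, 3, 5, 6, 7, 8, 9, 10); step 4 is a one-step branch.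

Steps most likely to fail:

1. Step 5. The chiral Lewis acid may discriminate poorly between the faces and between endo and exo approach of the hindered Z-β-silyl enal, or turn over slowly, so that enantiomeric purity or the C4/C5 relationship is eroded. Fallback: setting out from 5 and 7, the cycloaddition is promoted by stoichiometric Me2AlCl (CH2Cl2, −78 °C), which should give 8 together with the mirror-image cycloadduct F1 as the racemate. Condensation with (1R,2R)-N,N'-dimethyl-1,2-diphenylethane-1,2-diamine (Et2O, molecular sieves) gives the imidazolidine F2 from 8 and the diastereomeric imidazolidine F3 from F1. These are separated by chromatography, and mild acid hydrolysis of F2 (2% aqueous HCl, Et2O) comes back to the route at 8.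

2. Step 7. Proton loss from the C8 cation may outrun its capture by the carbonate, so that an alkene is formed instead of the C8–O bond. Fallback: setting out from 10, the same acid treatment is accepted to end in the trans-fused C7=C8 alkene F4. Mukaiyama hydration (cobalt bis(acetylacetonate) Co(C5H7O2)2, PhSiH3, O2, i-PrOH) should place the hydroxyl on the less hindered α face of the tertiary C8 radical and give the 8α-hydroxy 11-methyl carbonate F5. DBU in warm toluene closes F5 with loss of methanol and comes back to the route at 12.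

3. Step 9. SN2 attack of the weakly nucleophilic coumarin phenoxide at the β-branched C11 may be too slow, so that reversible attack at the carbonate carbonyl and thermal degradation take over. Fallback: setting out from 13, the cyclic carbonate is hydrolysed selectively (LiOH 1.1 equiv, THF–H2O, 0 °C; the neopentyl acetate reacts more slowly) to the 3β,8α,11-triol 13-acetate F6. Mitsunobu etherification of its only primary hydroxyl with 14 (PPh3, diisopropyl azodicarboxylate, THF, rt) comes back to the route at 15, which is methanolysed to 16 as in step 9.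

**Further compounds**

F1 | step 5 | enantiomer of 8, [(1R,2R,6S)-6-[dimethyl(phenyl)silyl]-1-formyl-2-[(3E)-5-(methoxycarbonyloxy)-3-methylpent-3-en-1-yl]-3-methylcyclohex-3-en-1-yl]methyl acetate | CC(=O)OC[C@@]1(C=O)[C@H](CC/C(C)=C/COC(=O)OC)C(C)=CC[C@@H]1[Si](C)(C)c1ccccc1
F2 | step 5 | (4R,5R)-1,3-dimethyl-4,5-diphenylimidazolidin-2-yl aminal of 8 | CC(=O)OC[C@]1(C2N(C)[C@H](c3ccccc3)[C@@H](c3ccccc3)N2C)[C@@H](CC/C(C)=C/COC(=O)OC)C(C)=CC[C@H]1[Si](C)(C)c1ccccc1
F3 | step 5 | (4R,5R)-1,3-dimethyl-4,5-diphenylimidazolidin-2-yl aminal of F1 | CC(=O)OC[C@@]1(C2N(C)[C@H](c3ccccc3)[C@@H](c3ccccc3)N2C)[C@H](CC/C(C)=C/COC(=O)OC)C(C)=CC[C@@H]1[Si](C)(C)c1ccccc1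
F4 | step 7 | 13-acetoxy-3β-[dimethyl(phenyl)silyl]-11-(methoxycarbonyloxy) trans-fused decal-7-ene (C7=C8) | CC(=O)OC[C@]1(C)[C@H]2CC=C(C)[C@@H](COC(=O)OC)[C@]2(C)CC[C@H]1[Si](C)(C)c1ccccc1
F5 | step 7 | 13-acetoxy-3β-[dimethyl(phenyl)silyl]-11-(methoxycarbonyloxy) trans-decalin-8α-ol | CC(=O)OC[C@]1(C)[C@H]2CC[C@](C)(O)[C@@H](COC(=O)OC)[C@]2(C)CC[C@H]1[Si](C)(C)c1ccccc1
F6 | step 9 | 13-acetoxy trans-decalin 3β,8α,11-triol | CC(=O)OC[C@]1(C)[C@H]2CC[C@](C)(O)[C@@H](CO)[C@]2(C)CC[C@H]1O
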